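The noon run got more partner than the midnight run, 2.3 equiv against 1.5 equiv, yet both stalled. Starting material read 45% and 58% at 6.00 h, then 44% and 58% at 10.0 h.

all flasks: starting material 16 mM
- midnight: partner 1.5 equiv; scavenger 0.30 equiv; run made earlier
- noon: partner 2.3 equiv; scavenger 0.30 equiv; run made earlier
- flask: partner 1.05 equiv; scavenger 0.300 equiv; time 8.0 h

- midnight (time / h: starting material / %, single product / %): 1.33: 70, 17; 3.00: 59, 22; 6.00: 58, 23; 10.0: 58, 20
- noon (time / h: starting material / %, single product / %): 1.33: 57, 23; 3.00: 49, 26; 6.00: 45, 27; 10.0: 44, 26

(each reading ± 1.5 percentage points)

- the earlier runs were read with a standard deviation of 1.5 percentage points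

1. amount of starting material at 8.0 h, in percent of the starting material charged
2. amount of single product at 8.0 h, in percent of the starting material charged
3. amount of other mono adduct at 8.0 h, in percent of the starting material charged
4. amount of double product at 8.0 h, in percent of the starting material charged

The bench rule counts one partner for one starting material, so by that rule 1.05 equiv should just finish this flask. The runs mark where that rule stops working. Take the starting material used, as a fraction of its charge, and divide by the equivalents of partner:

midnight: 0.280
noon: 0.243

Both lie far from one, and the noon ratio is smaller than the midnight one, so this ratio won't carry to a new charge. Suppose instead that partner fades on its own clock. Each equivalent then removes a fixed fraction of the starting material still present, so the logarithm should scale with the charge: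

midnight: 0.363 per equivalent
noon: 0.357 per equivalent
mean: 0.360 per equivalent

I call this mean the reach: the logarithm of [starting material] charged over [starting material] at the stall, per equivalent of partner. It was read at 16 mM with 0.30 equiv of scavenger, as in this flask. For this flask at 8.0 h, I reckon 68.5% of starting material.

The forecast says “the partner is being lost, not just used” and gives 69% starting material, 17.5% single product, 9.5% other mono adduct and 4% double product.

    starting material + partner → single product + released group (k = 0.270 L mol⁻¹ min⁻¹)
    starting material + partner → other mono adduct + released group (k = 0.0940 L mol⁻¹ min⁻¹)
    partner + single product → double product + released group (k = 0.160 L mol⁻¹ min⁻¹)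
    partner + other mono adduct → double product + released group (k = 0.0970 L mol⁻¹ min⁻¹)
    partner + single product → over-reaction product (k = 0.210 L mol⁻¹ min⁻¹)
    partner → decomposed reagent (k = 0.0110 min⁻¹)
    partner + released group ⇌ idle adduct, settled at all times (K = 150 L mol⁻¹)
    scavenger + released group → scavenged by-product (k = 37.0 L mol⁻¹ min⁻¹)

The flask gives 69.2% starting material, 18.9% single product, 7.56% other mono adduct and 2.14% double product, and each forecast value is right within the tolerance. Partner, the limiting reagent in this flask despite its 1.05 equiv, is down to 0.0595% of its charge, unbound, at 8.00 h, and starting material stands at 69.2% then and 69.1% at 80.0 h. This flask's own reach is 0.351 per equivalent, against 0.360 from the runs. For the neighbouring flask with 0.630 equiv of partner, the reach gives 79.7%, and that flask reads 80.3% of starting material.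

(The readings were computed from invented constants, and the scatter is random.)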